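**Plan**
- Retrosynthesis: the two ester C–O bonds are cut first, giving a cyclopentane diol (its 1,3-diol as acetonide) and two molecules of one (S)-acid whose aldehydes are diethyl acetals. Next the bond from the ring to the CH(CH2OH)2 carbon is cut (malonate Michael addition), and last the ring bonds CH2–CH(O) and CH(CH3)–CH(CH2O) (formal [3+2]).
- Enabling feature: in the cyclopentane the O-bearing carbon is next to the methyl-bearing carbon, which is the C=C of a prop-1-enyl ether. The other three ring carbons (CH2, CH, C–CH2O) are the vinyl group and the carbenoid carbon of an ester-substituted vinylcarbenoid.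
- Forward: the ring is made first from an (E)-enol ether and a vinyldiazoacetate, then come malonate addition, reduction, acetonide formation and debenzylation. The acid is made separately, both hydroxyls are esterified, and one acid hydrolysis frees all aldehydes and the diol.
- Stereochemistry: the methyl- and O-bearing ring carbons come from the chiral catalyst Rh2(R-DOSP)4, dirhodium tetrakis[(R)-N-(dodecylbenzenesulfonyl)prolinate], and the (E)-geometry of the enol ether. The other two ring centres settle all-trans under thermodynamic control. The (S) side-chain centres come from an oxazolidinone auxiliary, and the (E)-enals from a (Z)-vinyl bromide.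

Key step: step 3

Remark (assumption): Rh2(R-DOSP)4 is taken to select the face of the enol ether in the sense established for its cyclopropanation of styrenes and vinyl ethers; if the cyclopentene of step 3 forms as the other enantiomer, Rh2(S-DOSP)4 is used with no other change.
Remark (assumption): compounds marked as starting materials are taken as commercially available (4,4-diethoxybut-1-ene is sold as 3-butenal diethyl acetal).

**Step 1**
Reactants: 1 allyl benzyl ether
Product: 2 (E)-benzyl prop-1-enyl ether
Conditions: [Ir(cod)(PMePh2)2]PF6 (cat., activated with H2), THF, rt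
Reagents that add atoms: none
Why: The cationic iridium hydride isomerises allyl ethers to prop-1-enyl ethers by hydrometalation/β-hydride elimination (allyl-to-propenyl ether isomerisation), a process known to favour the (E)-isomer strongly, and no stereocentre is formed.

**Step 2**
Reactants: 3 methyl but-3-enoate
Product: 4 methyl 2-diazobut-3-enoate
Conditions: p-ABSA, DBU, MeCN, 0 °C
Reagents that add atoms: 4-acetamidobenzenesulfonyl azide (p-ABSA), CC(=O)Nc1ccc(cc1)S(=O)(=O)N=[N+]=[N-]
Why: Regitz diazo transfer, in which DBU forms the dienolate of the β,γ-unsaturated ester, its α-carbon attacks the terminal nitrogen of the sulfonyl azide and the sulfonamide is expelled; the vinyldiazoacetate is kept cold and used at once because it cyclises slowly to a pyrazole.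

**Step 3**
Reactants: 2 (E)-benzyl prop-1-enyl ether; 4 methyl 2-diazobut-3-enoate
Product: 6 methyl (4R,5R)-4-(benzyloxy)-5-methylcyclopent-1-ene-1-carboxylate, via vinylcyclopropane 5 (not isolated)
Conditions: Rh2(R-DOSP)4 (1 mol %), pentane, −78 °C → rt; then Et2AlCl (1 equiv), CH2Cl2, −78 °C
Reagents that add atoms: none
Why: The rhodium carbenoid from 4 is attacked at its carbenoid carbon by the nucleophilic β-carbon of enol ether 2, which forms the first C–C bond and an oxocarbenium/dienolate zwitterion that collapses to donor–acceptor vinylcyclopropane 5 or closes directly; Et2AlCl reopens 5 to the same ion pair, whose terminal carbon (the former vinyl CH2) bonds to the oxocarbenium carbon and forms the second C–C bond. The closest known reaction type is the formal [3+2] annulation of rhodium vinylcarbenoids with vinyl ethers by cyclopropanation and Lewis-acid-induced vinylcyclopropane-to-cyclopentene rearrangement. The cyclopentene is closed by this polar 1,3-shift, an intramolecular vinylogous Mukaiyama-type attack of the dienolate terminus on the oxocarbenium ion through a five-membered transition state. C-5 (methyl) is fixed in the first bond formation by the chiral catalyst, which selects the enantioface of the enol ether, and C-4 (benzyloxy) follows from the (E)-geometry of 2, since closure with retention inside the ion pair and the preference for a pseudo-equatorial benzyloxy group both place it trans to the methyl group. The step needs attack at the carbenoid carbon and not at the vinylogous terminus, which the methyl ester, the hydrocarbon solvent and the prolinate catalyst at low temperature favour, and it needs the enol ether to outcompete benzylic C–H insertion, which its far higher nucleophilicity secures.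

**Step 4**
Reactants: 6 methyl (4R,5R)-4-(benzyloxy)-5-methylcyclopent-1-ene-1-carboxylate; 7 dimethyl malonate
Product: 8 dimethyl 2-[(1R,2S,3R,4R)-4-(benzyloxy)-2-(methoxycarbonyl)-3-methylcyclopentyl]propanedioate
Conditions: 7 (3 equiv), NaOMe (0.3 equiv), MeOH, reflux
Reagents that add atoms: none
Why: Michael addition of sodium dimethyl malonate to C-2 of the cyclopentenecarboxylate under equilibrating conditions (retro-Michael and α-epimerisation both operate in methanolic methoxide), so the two new stereocentres should settle with the ester trans to the neighbouring methyl and the malonyl group trans to the ester, which is the all-trans ring required.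

**Step 5**
Reactants: 8 dimethyl 2-[(1R,2S,3R,4R)-4-(benzyloxy)-2-(methoxycarbonyl)-3-methylcyclopentyl]propanedioate
Product: 9 2-[(1R,2S,3R,4R)-4-(benzyloxy)-2-(hydroxymethyl)-3-methylcyclopentyl]propane-1,3-diol
Conditions: LiAlH4, THF, 0 °C → reflux; aq. NaOH work-up
Reagents that add atoms: none
Why: Hydride reduction of all three methyl esters by LiAlH4 (ester reduction) should give the triol without touching the benzyl ether or any stereocentre.

**Step 6**
Reactants: 9 2-[(1R,2S,3R,4R)-4-(benzyloxy)-2-(hydroxymethyl)-3-methylcyclopentyl]propane-1,3-diol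
Product: 10 [(1S,2R,3R,5R)-3-(benzyloxy)-5-(2,2-dimethyl-1,3-dioxan-5-yl)-2-methylcyclopentyl]methanol
Conditions: 2,2-dimethoxypropane, CSA (cat.), CH2Cl2, rt
Reagents that add atoms: 2,2-dimethoxypropane, COC(C)(C)OC
Why: Acid-catalysed transacetalisation (acetonide formation under thermodynamic control) closes the six-membered 1,3-dioxane on the 2-substituted propane-1,3-diol, the only hydroxyl pair that can form an unstrained cyclic acetonide, and leaves the ring hydroxymethyl group free.

**Step 7**
Reactants: 10 [(1S,2R,3R,5R)-3-(benzyloxy)-5-(2,2-dimethyl-1,3-dioxan-5-yl)-2-methylcyclopentyl]methanol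
Product: 11 (1R,2R,3S,4R)-4-(2,2-dimethyl-1,3-dioxan-5-yl)-3-(hydroxymethyl)-2-methylcyclopentan-1-ol
Conditions: H2 (1 atm), Pd/C, EtOAc, rt
Reagents that add atoms: none
Why: Hydrogenolysis of the benzyl ether over Pd/C in a neutral solvent (O-debenzylation) should free the secondary alcohol while the acetonide and all stereocentres stay untouched.

**Step 8**
Reactants: 12 (E)-but-2-enal (crotonaldehyde)
Product: 14 (Z)-2-bromobut-2-enal, via 2,3-dibromobutanal 13 (not isolated)
Conditions: Br2, CH2Cl2, 0 °C; then Et3N, 0 °C → rt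
Reagents that add atoms: bromine, BrBr
Why: Anti-addition of bromine gives the dibromide, from which triethylamine removes HBr by E1cB elimination through the enolate (bromination/dehydrobromination) to give the more stable (Z)-α-bromoenal, with bromine cis and formyl trans to methyl, the geometry that later becomes the (E)-enal of the target.

**Step 9**
Reactants: 14 (Z)-2-bromobut-2-enal
Product: 15 (Z)-2-bromo-1,1-diethoxybut-2-ene
Conditions: HC(OEt)3, p-TsOH (cat.), EtOH, rt
Reagents that add atoms: triethyl orthoformate, CCOC(OCC)OCC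
Why: Acid-catalysed acetal formation with the orthoformate as water scavenger protects the aldehyde as its diethyl acetal without affecting the alkene geometry and makes the vinyl bromide fit for halogen–lithium exchange.

**Step 10**
Reactants: 16 (R)-4-benzyloxazolidin-2-one; 17 acryloyl chloride
Product: 18 (R)-3-acryloyl-4-benzyloxazolidin-2-one
Conditions: n-BuLi, THF, −78 °C; then 17, −78 → 0 °C
Reagents that add atoms: none
Why: N-Acylation of the lithiated oxazolidinone with the acid chloride at low temperature (imide formation) gives the acrylimide, and no new stereocentre is formed.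

**Step 11**
Reactants: 18 (R)-3-acryloyl-4-benzyloxazolidin-2-one; 19 4,4-diethoxybut-1-ene
Product: 20 (R)-4-benzyl-3-[(E)-5,5-diethoxypent-2-enoyl]oxazolidin-2-one
Conditions: second-generation Hoveyda–Grubbs catalyst (5 mol %), 19 (3 equiv), CH2Cl2, 40 °C
Reagents that add atoms: none
Why: Olefin cross-metathesis between the electron-poor acrylimide, which does not homodimerise readily, and an excess of the terminal homoallylic acetal should give the (E)-enoyl imide selectively with loss of ethene.

**Step 12**
Reactants: 15 (Z)-2-bromo-1,1-diethoxybut-2-ene; 20 (R)-4-benzyl-3-[(E)-5,5-diethoxypent-2-enoyl]oxazolidin-2-one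
Product: 23 (R)-4-benzyl-3-[(3S,4E)-3-(2,2-diethoxyethyl)-4-(diethoxymethyl)hex-4-enoyl]oxazolidin-2-one, via alkenyllithium 21 (not isolated), via alkenylmagnesium bromide 22 (not isolated)
Conditions: 15, t-BuLi (2 equiv), Et2O, −78 °C; MgBr2·OEt2; CuBr·SMe2 (0.3 equiv), THF/Me2S; 20, −78 → −20 °C; aq. NH4Cl
Reagents that add atoms: none
Why: Bromine–lithium exchange with retention of alkene geometry, transmetalation to magnesium and copper-catalysed 1,4-addition to the N-enoyl oxazolidinone in its magnesium-chelated syn-s-cis conformation (auxiliary-controlled conjugate addition), in which the benzyl group shields one face so that the alkenyl group adds to the other and sets the (S) stereocentre.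

**Step 13**
Reactants: 23 (R)-4-benzyl-3-[(3S,4E)-3-(2,2-diethoxyethyl)-4-(diethoxymethyl)hex-4-enoyl]oxazolidin-2-one
Product: 24 (3S,4E)-3-(2,2-diethoxyethyl)-4-(diethoxymethyl)hex-4-enoic acid
Conditions: LiOH, H2O2, THF/H2O, 0 °C; Na2SO3; then cold dilute HCl to pH 4
Reagents that add atoms: hydrogen peroxide (as lithium hydroperoxide), OO
Why: Lithium hydroperoxide attacks the exocyclic imide carbonyl selectively (hydroperoxide cleavage of an N-acyl oxazolidinone) and releases the acid and the recoverable auxiliary under basic conditions that leave both acetals and the β-stereocentre untouched.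

**Step 14**
Reactants: 11 (1R,2R,3S,4R)-4-(2,2-dimethyl-1,3-dioxan-5-yl)-3-(hydroxymethyl)-2-methylcyclopentan-1-ol; 24 (3S,4E)-3-(2,2-diethoxyethyl)-4-(diethoxymethyl)hex-4-enoic acid
Product: 25 {(1S,2R,3R,5R)-5-(2,2-dimethyl-1,3-dioxan-5-yl)-3-{[(3S,4E)-3-(2,2-diethoxyethyl)-4-(diethoxymethyl)hex-4-enoyl]oxy}-2-methylcyclopentyl}methyl (3S,4E)-3-(2,2-diethoxyethyl)-4-(diethoxymethyl)hex-4-enoate
Conditions: 24 (2.4 equiv), DCC, DMAP (cat.), CH2Cl2, 0 °C → rt
Reagents that add atoms: none
Why: Carbodiimide/DMAP (Steglich) esterification should acylate both the primary and the secondary hydroxyl with an excess of the acid, whose stereocentre is β to the carboxyl and cannot epimerise, while the carbinol configuration is retained.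

**Step 15**
Reactants: 25 protected bis-ester (name as in step 14)
Product: 26 {(1S,2R,3R,5R)-5-(1,3-dihydroxypropan-2-yl)-3-{[(3S,4E)-4-formyl-3-(2-oxoethyl)hex-4-enoyl]oxy}-2-methylcyclopentyl}methyl (3S,4E)-4-formyl-3-(2-oxoethyl)hex-4-enoate (target)
Conditions: 1 M aq. HCl–THF (1:4), 0 °C → rt
Reagents that add atoms: water, O
Why: Dilute aqueous acid should hydrolyse the four diethyl acetals and the acetonide in one operation (acetal hydrolysis) under conditions that spare the two esters, and the conjugation of each unmasked enal preserves the (E)-geometry fixed at the vinyl bromide stage.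

**Compound list**
1 | allyl benzyl ether | C=CCOCc1ccccc1 | starting material
2 | (E)-benzyl prop-1-enyl ether | C/C=C/OCc1ccccc1 | intermediate
3 | methyl but-3-enoate | COC(=O)CC=C | starting material
4 | methyl 2-diazobut-3-enoate | COC(=O)C(=[N+]=[N-])C=C | intermediate
5 | methyl (1S,2S,3R)-2-(benzyloxy)-1-ethenyl-3-methylcyclopropane-1-carboxylate | COC(=O)[C@]1(C=C)[C@@H](OCc2ccccc2)[C@@H]1C | intermediate (not isolated)
6 | methyl (4R,5R)-4-(benzyloxy)-5-methylcyclopent-1-ene-1-carboxylate | COC(=O)C1=CC[C@@H](OCc2ccccc2)[C@@H]1C | intermediate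
7 | dimethyl malonate | COC(=O)CC(=O)OC | starting material
8 | dimethyl 2-[(1R,2S,3R,4R)-4-(benzyloxy)-2-(methoxycarbonyl)-3-methylcyclopentyl]propanedioate | COC(=O)[C@@H]1[C@@H](C)[C@H](OCc2ccccc2)C[C@H]1C(C(=O)OC)C(=O)OC | intermediate
9 | 2-[(1R,2S,3R,4R)-4-(benzyloxy)-2-(hydroxymethyl)-3-methylcyclopentyl]propane-1,3-diol | OC[C@@H]1[C@@H](C)[C@H](OCc2ccccc2)C[C@H]1C(CO)CO | intermediate
10 | [(1S,2R,3R,5R)-3-(benzyloxy)-5-(2,2-dimethyl-1,3-dioxan-5-yl)-2-methylcyclopentyl]methanol | OC[C@@H]1[C@@H](C)[C@H](OCc2ccccc2)C[C@H]1C3COC(C)(C)OC3 | intermediate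
11 | (1R,2R,3S,4R)-4-(2,2-dimethyl-1,3-dioxan-5-yl)-3-(hydroxymethyl)-2-methylcyclopentan-1-ol | OC[C@@H]1[C@@H](C)[C@H](O)C[C@H]1C2COC(C)(C)OC2 | intermediate
12 | (E)-but-2-enal (crotonaldehyde) | C/C=C/C=O | starting material
13 | (2R*,3S*)-2,3-dibromobutanal (racemic; one enantiomer drawn) | C[C@H](Br)[C@H](Br)C=O | intermediate (not isolated)
14 | (Z)-2-bromobut-2-enal | C/C=C(\Br)C=O | intermediate
15 | (Z)-2-bromo-1,1-diethoxybut-2-ene | C/C=C(\Br)C(OCC)OCC | intermediate
16 | (R)-4-benzyloxazolidin-2-one | O=C1N[C@H](Cc2ccccc2)CO1 | starting material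
17 | acryloyl chloride | C=CC(=O)Cl | starting material
18 | (R)-3-acryloyl-4-benzyloxazolidin-2-one | C=CC(=O)N1[C@H](Cc2ccccc2)COC1=O | intermediate
19 | 4,4-diethoxybut-1-ene | C=CCC(OCC)OCC | starting material
20 | (R)-4-benzyl-3-[(E)-5,5-diethoxypent-2-enoyl]oxazolidin-2-one | CCOC(OCC)C/C=C/C(=O)N1[C@H](Cc2ccccc2)COC1=O | intermediate
21 | (E)-(1,1-diethoxybut-2-en-2-yl)lithium | C/C=C(\[Li])C(OCC)OCC | intermediate (not isolated)
22 | (Z)-(1,1-diethoxybut-2-en-2-yl)magnesium bromide | C/C=C(\[Mg]Br)C(OCC)OCC | intermediate (not isolated)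
23 | (R)-4-benzyl-3-[(3S,4E)-3-(2,2-diethoxyethyl)-4-(diethoxymethyl)hex-4-enoyl]oxazolidin-2-one | C/C=C(/C(OCC)OCC)[C@@H](CC(OCC)OCC)CC(=O)N1[C@H](Cc2ccccc2)COC1=O | intermediate
24 | (3S,4E)-3-(2,2-diethoxyethyl)-4-(diethoxymethyl)hex-4-enoic acid | C/C=C(/C(OCC)OCC)[C@@H](CC(OCC)OCC)CC(=O)O | intermediate
25 | {(1S,2R,3R,5R)-5-(2,2-dimethyl-1,3-dioxan-5-yl)-3-{[(3S,4E)-3-(2,2-diethoxyethyl)-4-(diethoxymethyl)hex-4-enoyl]oxy}-2-methylcyclopentyl}methyl (3S,4E)-3-(2,2-diethoxyethyl)-4-(diethoxymethyl)hex-4-enoate | C/C=C(/C(OCC)OCC)[C@@H](CC(OCC)OCC)CC(=O)OC[C@@H]1[C@@H](C)[C@H](OC(=O)C[C@H](CC(OCC)OCC)/C(C(OCC)OCC)=C\C)C[C@H]1C2COC(C)(C)OC2 | intermediate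
26 | {(1S,2R,3R,5R)-5-(1,3-dihydroxypropan-2-yl)-3-{[(3S,4E)-4-formyl-3-(2-oxoethyl)hex-4-enoyl]oxy}-2-methylcyclopentyl}methyl (3S,4E)-4-formyl-3-(2-oxoethyl)hex-4-enoate | C/C=C(/C=O)[C@@H](CC=O)CC(=O)OC[C@@H]1[C@@H](C)[C@H](OC(=O)C[C@H](CC=O)/C(C=O)=C\C)C[C@H]1C(CO)CO | target

**Step count and risks**
Total step count: 15. Longest linear sequence: 8 steps (steps 2, 3, 4, 5, 6, 7, 14 and 15).

Step 3 may fail through sluggish or poorly enantioselective reaction of the trans-disubstituted enol ether, through attack at the vinylogous terminus of the carbenoid (wrong regiochemistry), or through loss of the trans relationship during ring closure. The fallback sets out from 1 and 4 and comes back at 25. Allyl benzyl ether 1 is isomerised with KOtBu in DMSO to (Z)-benzyl prop-1-enyl ether F1, since cis-enol ethers are the best substrates for donor/acceptor carbenoids. F1 and 4 with Rh2(S-DOSP)4 should give the isolable methyl (1R,2R,3R)-2-(benzyloxy)-1-ethenyl-3-methylcyclopropane-1-carboxylate F2, which Et2AlCl expands to methyl (4S,5R)-4-(benzyloxy)-5-methylcyclopent-1-ene-1-carboxylate F3, correct at the methyl carbon and epimeric at the O-bearing carbon. Under the conditions of steps 4 to 7, F3 is carried to dimethyl 2-[(1R,2S,3R,4S)-4-(benzyloxy)-2-(methoxycarbonyl)-3-methylcyclopentyl]propanedioate F4, 2-[(1R,2S,3R,4S)-4-(benzyloxy)-2-(hydroxymethyl)-3-methylcyclopentyl]propane-1,3-diol F5, [(1S,2R,3S,5R)-3-(benzyloxy)-5-(2,2-dimethyl-1,3-dioxan-5-yl)-2-methylcyclopentyl]methanol F6 and (1S,2R,3S,4R)-4-(2,2-dimethyl-1,3-dioxan-5-yl)-3-(hydroxymethyl)-2-methylcyclopentan-1-ol F7. A Mitsunobu reaction of F7 with acid 24 (PPh3, DIAD, THF) then esterifies the primary alcohol and the secondary alcohol with inversion, which corrects the carbinol centre and arrives at 25.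

Step 4 may fail through incomplete equilibration, so that a kinetic mixture of epimers at the malonyl-bearing carbon persists, or through slow addition to the hindered enoate. The fallback sets out from 6 and comes back at 9. Ester 6 is reduced with i-Bu2AlH to [(4R,5R)-4-(benzyloxy)-5-methylcyclopent-1-en-1-yl]methanol F8 and oxidised with MnO2 to (4R,5R)-4-(benzyloxy)-5-methylcyclopent-1-ene-1-carbaldehyde F9. The enal should take up dimethyl malonate 7 under catalytic NaOMe far more readily and reversibly than the enoate, and the adduct dimethyl 2-[(1R,2S,3R,4R)-4-(benzyloxy)-2-formyl-3-methylcyclopentyl]propanedioate F10 epimerises freely at the formyl-bearing carbon, so the all-trans isomer is reached under mild conditions. LiAlH4 reduces F10 to triol 9.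

Step 12 may fail through poor transfer of the hindered, acetal-bearing alkenyl group from copper, or through erosion of facial selectivity if the acetal oxygens disturb the magnesium chelate. The fallback sets out from 15 and 19 and comes back at 24, replacing auxiliary control by catalyst control. Cross-metathesis of ethyl acrylate with 19 gives ethyl (E)-5,5-diethoxypent-2-enoate F11. Bromide 15 is converted by bromine–lithium exchange and trapping with 2-isopropoxy-4,4,5,5-tetramethyl-1,3,2-dioxaborolane into (E)-2-(1,1-diethoxybut-2-en-2-yl)-4,4,5,5-tetramethyl-1,3,2-dioxaborolane F12. A Hayashi–Miyaura conjugate addition of F12 to F11 with Rh(acac)(C2H4)2 and the BINAP enantiomer that delivers the 3S adduct should give ethyl (3S,4E)-3-(2,2-diethoxyethyl)-4-(diethoxymethyl)hex-4-enoate F13, and saponification with LiOH gives 24.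

**Further compounds**
F1 | step 3 | (Z)-benzyl prop-1-enyl ether | C/C=C\OCc1ccccc1
F2 | step 3 | methyl (1R,2R,3R)-2-(benzyloxy)-1-ethenyl-3-methylcyclopropane-1-carboxylate | COC(=O)[C@@]1(C=C)[C@H](OCc2ccccc2)[C@@H]1C
F3 | step 3 | methyl (4S,5R)-4-(benzyloxy)-5-methylcyclopent-1-ene-1-carboxylate | COC(=O)C1=CC[C@H](OCc2ccccc2)[C@@H]1C
F4 | step 3 | dimethyl 2-[(1R,2S,3R,4S)-4-(benzyloxy)-2-(methoxycarbonyl)-3-methylcyclopentyl]propanedioate | COC(=O)[C@@H]1[C@@H](C)[C@@H](OCc2ccccc2)C[C@H]1C(C(=O)OC)C(=O)OC
F5 | step 3 | 2-[(1R,2S,3R,4S)-4-(benzyloxy)-2-(hydroxymethyl)-3-methylcyclopentyl]propane-1,3-diol | OC[C@@H]1[C@@H](C)[C@@H](OCc2ccccc2)C[C@H]1C(CO)CO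
F6 | step 3 | [(1S,2R,3S,5R)-3-(benzyloxy)-5-(2,2-dimethyl-1,3-dioxan-5-yl)-2-methylcyclopentyl]methanol | OC[C@@H]1[C@@H](C)[C@@H](OCc2ccccc2)C[C@H]1C3COC(C)(C)OC3
F7 | step 3 | (1S,2R,3S,4R)-4-(2,2-dimethyl-1,3-dioxan-5-yl)-3-(hydroxymethyl)-2-methylcyclopentan-1-ol | OC[C@@H]1[C@@H](C)[C@@H](O)C[C@H]1C2COC(C)(C)OC2
F8 | step 4 | [(4R,5R)-4-(benzyloxy)-5-methylcyclopent-1-en-1-yl]methanol | OCC1=CC[C@@H](OCc2ccccc2)[C@@H]1C
F9 | step 4 | (4R,5R)-4-(benzyloxy)-5-methylcyclopent-1-ene-1-carbaldehyde | O=CC1=CC[C@@H](OCc2ccccc2)[C@@H]1C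
F10 | step 4 | dimethyl 2-[(1R,2S,3R,4R)-4-(benzyloxy)-2-formyl-3-methylcyclopentyl]propanedioate | O=C[C@@H]1[C@@H](C)[C@H](OCc2ccccc2)C[C@H]1C(C(=O)OC)C(=O)OC
F11 | step 12 | ethyl (E)-5,5-diethoxypent-2-enoate | CCOC(=O)/C=C/CC(OCC)OCC
F12 | step 12 | (E)-2-(1,1-diethoxybut-2-en-2-yl)-4,4,5,5-tetramethyl-1,3,2-dioxaborolane | C/C=C(\B1OC(C)(C)C(C)(C)O1)C(OCC)OCC
F13 | step 12 | ethyl (3S,4E)-3-(2,2-diethoxyethyl)-4-(diethoxymethyl)hex-4-enoate | C/C=C(/C(OCC)OCC)[C@@H](CC(OCC)OCC)CC(=O)OCC
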